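**Plan**

1. Hydroazulene numbers are used for every intermediate: C1 = CH carrying the side chain, C3a = quaternary methyl carbon, C5 = C=O, C6/C7 = epoxide, C8a = fusion CH, chain C9–C14. The ring C3a–C4–C5–C6–C7–C8–C8a is the six-membered ring of a trans-hydrindan-5-one with one extra CH(CH3) carbon, C6, between carbonyl C5 and methylene C7. A diazoethane insertion can supply exactly this carbon.
2. Retrosynthetic cuts, in order: the acetate; C9–C10 (C1 acetyl plus a chiral C10–C14 organometallic); the epoxide oxygen and the C6=C7 unsaturation; C5–C6 and C6–C7 (back to the hydrindanone); C7–C8 (radical closure); C3a–C4 (Claisen). What remains is a cyclopentene made from limonene.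
3. Forward order: five-membered ring (ring contraction of limonene), six-membered ring (6-endo radical cyclisation), seven-membered ring (one-carbon enlargement), oxirane, side chain.
4. Stereochemistry: C1 comes from (S)-limonene and relays to C3a (Claisen anti to isopropenyl) and to C8a (H delivery anti to methyl and isopropenyl). The angular methyl steers hydride at C5, and the C5 carbinol directs the epoxide (C6, C7) before it is oxidised. C9 follows Felkin–Anh control by C1, and C12 comes from an (S)-HYTRA acetate aldol.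

Key step: step 9

Remark: centres that are erased later (epoxide and diol carbons of the limonene derivatives, the aldol carbons, the betaine carbons, the ozonide carbon) are left open in the SMILES. The ring-expanded ketone is drawn as its 6S epimer, although either C6 epimer serves.

Step 1
Reactants: 1 (S)-(−)-limonene
Product: 2 (4S)-limonene 1,2-oxide (cis/trans mixture)
Conditions: mCPBA (1.0 equiv), NaHCO3, CH2Cl2, 0 °C
Reagents that add atoms: mCPBA, O=C(OO)c1cccc(Cl)c1
Why: Prilezhaev epoxidation should be faster at the trisubstituted ring alkene than at the 1,1-disubstituted isopropenyl group, and the new epoxide centres are lost in step 2.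

Step 2
Reactants: 2 (4S)-limonene 1,2-oxide
Product: 4 (3S)-6-oxo-3-(prop-1-en-2-yl)heptanal, via trans-diol 3 (not isolated)
Conditions: H5IO6, THF–H2O, 0 °C to rt
Reagents that add atoms: water, O
Why: Acidic epoxide hydrolysis followed by Malaprade glycol cleavage in one pot should open the six-membered ring and leave the isopropenyl group and the stereocentre untouched.

Step 3
Reactants: 4 (3S)-6-oxo-3-(prop-1-en-2-yl)heptanal
Product: 6 (5R)-2-methyl-5-(prop-1-en-2-yl)cyclopent-1-ene-1-carbaldehyde, via aldol adduct 5 (not isolated)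
Conditions: piperidine (cat.), AcOH (cat.), toluene, reflux, Dean–Stark
Reagents that add atoms: none
Why: In this amine-catalysed intramolecular aldol condensation the aldehyde becomes the enamine nucleophile, so its α-carbon (C8a) attacks the methyl ketone (C3a) and closes the five-membered ring, while C1–H is not vinylogously acidic and keeps its configuration.

Step 4
Reactants: 6 (5R)-2-methyl-5-(prop-1-en-2-yl)cyclopent-1-ene-1-carbaldehyde
Product: 7 [(5R)-2-methyl-5-(prop-1-en-2-yl)cyclopent-1-en-1-yl]methanol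
Conditions: NaBH4, CeCl3·7H2O, MeOH, 0 °C
Reagents that add atoms: none
Why: Luche reduction should give clean 1,2-reduction of the tetrasubstituted enal to the allylic alcohol.

Step 5
Reactants: 7 [(5R)-2-methyl-5-(prop-1-en-2-yl)cyclopent-1-en-1-yl]methanol; 8 2-methoxypropene
Product: 10 1-[(1R,3R)-1-methyl-2-methylidene-3-(prop-1-en-2-yl)cyclopentyl]propan-2-one, via allyl isopropenyl ether 9 (not isolated)
Conditions: 8 (10 equiv), EtCO2H (cat.), toluene, sealed tube, 160 °C
Reagents that add atoms: none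
Why: Acid-catalysed vinyl ether exchange and ketone Claisen [3,3] rearrangement form C3a–C4 on the ring face anti to the neighbouring isopropenyl group, which should set the quaternary centre with its methyl cis to isopropenyl and deliver C4, C5 and C7 at once.

Step 6
Reactants: 10 1-[(1R,3R)-1-methyl-2-methylidene-3-(prop-1-en-2-yl)cyclopentyl]propan-2-one
Product: 12 1-[(1R,3R)-1-methyl-2-methylidene-3-(prop-1-en-2-yl)cyclopentyl]-3-(phenylselanyl)propan-2-one, via lithium enolate 11 (not isolated)
Conditions: LDA, THF, −78 °C; PhSeCl, −78 °C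
Reagents that add atoms: benzeneselenenyl chloride, Cl[Se]c1ccccc1
Why: Kinetic deprotonation should take the methyl group (C7) rather than the neopentyl methylene C4, and the enolate is selenenylated faster than either alkene reacts.

Step 7
Reactants: 12 1-[(1R,3R)-1-methyl-2-methylidene-3-(prop-1-en-2-yl)cyclopentyl]-3-(phenylselanyl)propan-2-one
Product: 13 (1S,3aR,7aS)-3a-methyl-1-(prop-1-en-2-yl)octahydro-5H-inden-5-one (trans-fused)
Conditions: Bu3SnH (slow addition), AIBN, benzene (5 mM), 80 °C
Reagents that add atoms: none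
Why: In this tin hydride radical cyclisation the α-keto radical at C7 adds 6-endo-trig to the CH2 terminus of the exocyclic alkene (5-exo would create two adjacent quaternary carbons, and the isopropenyl group lies out of reach on the other face), and the tertiary C8a radical should take hydrogen from the face opposite both the 3a-methyl and the isopropenyl group, giving the trans fusion.

Step 8
Reactants: 14 N-ethyl-N-nitrosourea
Product: 15 diazoethane (dried ethereal solution, used at once)
Conditions: 40% aq KOH, Et2O, −10 to 0 °C; decant, dry over KOH pellets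
Reagents that add atoms: none
Why: Base-induced decomposition of an N-alkyl-N-nitrosourea is the standard preparation of a simple diazoalkane.

Step 9
Reactants: 13 (1S,3aR,7aS)-3a-methyl-1-(prop-1-en-2-yl)octahydro-5H-inden-5-one; 15 diazoethane
Product: 17 (1S,3aR,6S,8aS)-3a,6-dimethyl-1-(prop-1-en-2-yl)octahydroazulen-5(1H)-one (either C6 epimer), via diazonium alkoxide 16 (not isolated)
Conditions: Sc(OTf)3 (10 mol %), 15 (1.5 equiv), CH2Cl2–Et2O, −78 to −30 °C
Reagents that add atoms: none
Why: The Sc(III)-activated C5 carbonyl is attacked by the carbon of 15 along the equatorial path (the axial path is blocked by the 3a-methyl group) to give betaine 16, and the ring bond antiperiplanar to C–N2+ shifts as nitrogen leaves. The closest known reaction type is the Lewis acid-catalysed diazoalkane homologation of cyclohexanones to 2-alkylcycloheptanones (Büchner–Curtius–Schlotterbeck addition with a Tiffeneau–Demjanov-type 1,2-shift). The seven-membered ring is formed by ring enlargement and not by cyclisation, the C5–C7 bond of the six-membered ring being exchanged for C5–C6 and C6–C7. The step needs migration of the open methylene C7 rather than neopentyl C4, because the rotamer that aligns C4 forces the methyl group on the diazo carbon gauche to C4 and its quaternary neighbour C3a, whereas aligning C7 leaves that methyl group on the free side. A second insertion should be slow, since the α-branched cycloheptanone 17 is a poorer electrophile than cyclohexanone 13, and the isopropenyl group is inert to the reagent at this temperature. C6 is formed without reliable control and can epimerise through the enol, which does no harm because it becomes sp2 in step 10, and C1, C3a and C8a are not touched.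

Step 10
Reactants: 17 (1S,3aR,6S,8aS)-3a,6-dimethyl-1-(prop-1-en-2-yl)octahydroazulen-5(1H)-one
Product: 18 (1S,3aR,8aS)-3a,6-dimethyl-1-(prop-1-en-2-yl)-2,3,3a,4,8,8a-hexahydroazulen-5(1H)-one
Conditions: IBX (2 equiv), DMSO–fluorobenzene, 65–70 °C
Reagents that add atoms: none
Why: IBX dehydrogenation of the ketone through its enol can only give the C6=C7 enone, because C4 adjoins quaternary C3a and has no β-hydrogen to lose.

Step 11
Reactants: 18 (1S,3aR,8aS)-3a,6-dimethyl-1-(prop-1-en-2-yl)-2,3,3a,4,8,8a-hexahydroazulen-5(1H)-one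
Product: 19 (1S,3aR,5R,8aS)-3a,6-dimethyl-1-(prop-1-en-2-yl)-1,2,3,3a,4,5,8,8a-octahydroazulen-5-ol (5-OH cis to the 3a-methyl)
Conditions: NaBH4, CeCl3·7H2O, MeOH, −78 to −20 °C
Reagents that add atoms: none
Why: In this Luche 1,2-reduction hydride should arrive on the face opposite the axial 3a-methyl group, which stands 1,3 to C5, placing the hydroxyl cis to that methyl, and the carbinol also masks C5 for the later organometallic step.

Step 12
Reactants: 19 (1S,3aR,5R,8aS)-3a,6-dimethyl-1-(prop-1-en-2-yl)-1,2,3,3a,4,5,8,8a-octahydroazulen-5-ol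
Product: 20 (1S,3aR,5R,6R,7S,8aS)-6,7-epoxy-3a,6-dimethyl-1-(prop-1-en-2-yl)decahydroazulen-5-ol (epoxide O and 5-OH cis to the 3a-methyl)
Conditions: VO(acac)2 (5 mol %), t-BuOOH, CH2Cl2, 0 °C
Reagents that add atoms: tert-butyl hydroperoxide, CC(C)(C)OO
Why: Vanadium-catalysed hydroxyl-directed epoxidation delivers oxygen syn to the allylic alcohol, which sets C6 and C7 on the methyl-bearing face, and leaves the undirected isopropenyl group alone.

Step 13
Reactants: 20 (1S,3aR,5R,6R,7S,8aS)-6,7-epoxy-3a,6-dimethyl-1-(prop-1-en-2-yl)decahydroazulen-5-ol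
Product: 22 1-[(1S,3aR,5R,6R,7S,8aS)-6,7-epoxy-5-hydroxy-3a,6-dimethyldecahydroazulen-1-yl]ethan-1-one, via secondary ozonide 21 (not isolated)
Conditions: O3, CH2Cl2, −78 °C; PPh3, −78 °C to rt
Reagents that add atoms: ozone, [O-][O+]=O
Why: Ozonolysis of the only remaining alkene with a neutral reductive work-up should give the C1 acetyl group without epimerising C1.

Step 14
Reactants: 23 (S)-2-hydroxy-1,2,2-triphenylethyl acetate [(S)-HYTRA]; 24 methacrolein
Product: 26 (S)-2-hydroxy-1,2,2-triphenylethyl (3S)-3-hydroxy-4-methylpent-4-enoate, via dilithio enolate 25 (not isolated)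
Conditions: LDA (2.2 equiv), THF, −78 to 0 °C; 24, THF–2-methylbutane, −125 °C; H2O; recrystallise
Reagents that add atoms: none
Why: In this auxiliary-controlled acetate aldol addition the doubly deprotonated (S)-auxiliary is known to give the (S)-carbinol with α-branched aldehydes, which sets C12, and crystallisation should raise the diastereomeric purity.

Step 15
Reactants: 26 (S)-2-hydroxy-1,2,2-triphenylethyl (3S)-3-hydroxy-4-methylpent-4-enoate
Product: 27 (S)-2-hydroxy-1,2,2-triphenylethyl (3S)-3-[(tert-butyldimethylsilyl)oxy]-4-methylpent-4-enoate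
Conditions: TBSOTf, 2,6-lutidine, CH2Cl2, −78 to 0 °C
Reagents that add atoms: tert-butyldimethylsilyl triflate, CC(C)(C)[Si](C)(C)OS(=O)(=O)C(F)(F)F
Why: Silylation should take the secondary allylic alcohol, because the diphenyl carbinol of the auxiliary is too hindered to compete.

Step 16
Reactants: 27 (S)-2-hydroxy-1,2,2-triphenylethyl (3S)-3-[(tert-butyldimethylsilyl)oxy]-4-methylpent-4-enoate
Product: 28 (3S)-3-[(tert-butyldimethylsilyl)oxy]-4-methylpent-4-en-1-ol
Conditions: DIBAL-H (4 equiv), CH2Cl2, −78 to 0 °C; Rochelle salt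
Reagents that add atoms: none
Why: Hydride reduction of the ester gives the primary alcohol and releases the auxiliary diol, and the non-basic aluminium alkoxide should not provoke silyl migration.

Step 17
Reactants: 28 (3S)-3-[(tert-butyldimethylsilyl)oxy]-4-methylpent-4-en-1-ol
Product: 29 tert-butyl{[(3S)-5-iodo-2-methylpent-1-en-3-yl]oxy}dimethylsilane
Conditions: I2, PPh3, imidazole, CH2Cl2, 0 °C
Reagents that add atoms: iodine, II
Why: Appel-type iodination of a primary alcohol proceeds by SN2 at C10 and does not touch C12.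

Step 18
Reactants: 22 1-[(1S,3aR,5R,6R,7S,8aS)-6,7-epoxy-5-hydroxy-3a,6-dimethyldecahydroazulen-1-yl]ethan-1-one; 29 tert-butyl{[(3S)-5-iodo-2-methylpent-1-en-3-yl]oxy}dimethylsilane
Product: 32 (2S,5S)-5-[(tert-butyldimethylsilyl)oxy]-2-[(1S,3aR,5R,6R,7S,8aS)-6,7-epoxy-5-hydroxy-3a,6-dimethyldecahydroazulen-1-yl]-6-methylhept-6-en-2-ol, via organolithium 30 (not isolated), via organocerium reagent 31 (not isolated)
Conditions: 29 (2.5 equiv), t-BuLi (5 equiv), Et2O–pentane, −78 °C; CeCl3, THF, −78 °C; then 22, −78 °C; H2O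
Reagents that add atoms: none
Why: Iodine–lithium exchange, transmetalation to the weakly basic organocerium reagent and 1,2-addition to the methyl ketone (one equivalent is spent on the 5-OH) should follow the Felkin–Anh model, with C8a anti to incoming C10, the carbonyl oxygen next to C2 and the acetyl methyl next to H1, which leads to the 9S carbinol, while the syn epoxy alkoxide cannot undergo Payne rearrangement.

Step 19
Reactants: 32 (2S,5S)-5-[(tert-butyldimethylsilyl)oxy]-2-[(1S,3aR,5R,6R,7S,8aS)-6,7-epoxy-5-hydroxy-3a,6-dimethyldecahydroazulen-1-yl]-6-methylhept-6-en-2-ol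
Product: 33 (1S,3aR,6S,7S,8aS)-1-[(2S,5S)-5-[(tert-butyldimethylsilyl)oxy]-2-hydroxy-6-methylhept-6-en-2-yl]-6,7-epoxy-3a,6-dimethyloctahydroazulen-5(1H)-one
Conditions: Dess–Martin periodinane, NaHCO3, CH2Cl2, 0 °C to rt
Reagents that add atoms: none
Why: Dess–Martin oxidation converts the only secondary alcohol into the epoxy ketone, while the tertiary C9 alcohol, the silyl ether and the alkene are inert.

Step 20
Reactants: 33 (1S,3aR,6S,7S,8aS)-1-[(2S,5S)-5-[(tert-butyldimethylsilyl)oxy]-2-hydroxy-6-methylhept-6-en-2-yl]-6,7-epoxy-3a,6-dimethyloctahydroazulen-5(1H)-one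
Product: 34 (1S,3aR,6S,7S,8aS)-1-[(2S,5S)-2,5-dihydroxy-6-methylhept-6-en-2-yl]-6,7-epoxy-3a,6-dimethyloctahydroazulen-5(1H)-one
Conditions: HF·pyridine, pyridine, THF, 0 °C to rt
Reagents that add atoms: none
Why: Buffered fluoride desilylation avoids base-sensitive epoxy ketone chemistry, and the 9-OH lies on the same face as the oxirane oxygen, so it cannot open the epoxide from the rear.

Step 21
Reactants: 34 (1S,3aR,6S,7S,8aS)-1-[(2S,5S)-2,5-dihydroxy-6-methylhept-6-en-2-yl]-6,7-epoxy-3a,6-dimethyloctahydroazulen-5(1H)-one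
Product: 35 (3S,6S)-6-[(1S,3aR,6S,7S,8aS)-6,7-epoxy-3a,6-dimethyl-5-oxodecahydroazulen-1-yl]-6-hydroxy-2-methylhept-1-en-3-yl acetate (CNP0165281.1)
Conditions: Ac2O, pyridine, DMAP (cat.), CH2Cl2, 0 °C
Reagents that add atoms: acetic anhydride, CC(=O)OC(C)=O
Why: Mild acylation should acetylate the secondary allylic C12 alcohol and leave the hindered tertiary C9 alcohol free.

**Compound list**

1 | (S)-(−)-limonene | C=C(C)[C@H]1CCC(C)=CC1 | starting material
2 | (4S)-limonene 1,2-oxide | C=C(C)[C@H]1CCC2(C)OC2C1 | intermediate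
3 | (4S)-p-menth-8-ene-1,2-diol | C=C(C)[C@H]1CCC(C)(O)C(O)C1 | intermediate
4 | (3S)-6-oxo-3-(prop-1-en-2-yl)heptanal | C=C(C)[C@H](CC=O)CCC(C)=O | intermediate
5 | (5S)-2-hydroxy-2-methyl-5-(prop-1-en-2-yl)cyclopentane-1-carbaldehyde | C=C(C)[C@H]1CCC(C)(O)C1C=O | intermediate
6 | (5R)-2-methyl-5-(prop-1-en-2-yl)cyclopent-1-ene-1-carbaldehyde | C=C(C)[C@H]1CCC(C)=C1C=O | intermediate
7 | [(5R)-2-methyl-5-(prop-1-en-2-yl)cyclopent-1-en-1-yl]methanol | C=C(C)[C@H]1CCC(C)=C1CO | intermediate
8 | 2-methoxypropene | C=C(C)OC | starting material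
9 | isopropenyl ether of 7 | C=C(C)[C@H]1CCC(C)=C1COC(C)=C | intermediate
10 | 1-[(1R,3R)-1-methyl-2-methylidene-3-(prop-1-en-2-yl)cyclopentyl]propan-2-one | C=C(C)[C@H]1CC[C@](C)(CC(C)=O)C1=C | intermediate
11 | kinetic lithium enolate of 10 | C=C(C)[C@H]1CC[C@](C)(CC(=C)[O-])C1=C.[Li+] | intermediate
12 | 1-[(1R,3R)-1-methyl-2-methylidene-3-(prop-1-en-2-yl)cyclopentyl]-3-(phenylselanyl)propan-2-one | C=C(C)[C@H]1CC[C@](C)(CC(=O)C[Se]c2ccccc2)C1=C | intermediate
13 | (1S,3aR,7aS)-3a-methyl-1-(prop-1-en-2-yl)octahydro-5H-inden-5-one | C=C(C)[C@H]1CC[C@]2(C)CC(=O)CC[C@@H]12 | intermediate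
14 | N-ethyl-N-nitrosourea | CCN(N=O)C(N)=O | starting material
15 | diazoethane | CC=[N+]=[N-] | intermediate
16 | β-diazonium alkoxide from 13 and 15 (scandium-bound) | C=C(C)[C@H]1CC[C@]2(C)CC([O-])(C(C)[N+]#N)CC[C@@H]12 | intermediate
17 | (1S,3aR,6S,8aS)-3a,6-dimethyl-1-(prop-1-en-2-yl)octahydroazulen-5(1H)-one | C=C(C)[C@H]1CC[C@]2(C)CC(=O)[C@@H](C)CC[C@@H]12 | intermediate
18 | (1S,3aR,8aS)-3a,6-dimethyl-1-(prop-1-en-2-yl)-2,3,3a,4,8,8a-hexahydroazulen-5(1H)-one | C=C(C)[C@H]1CC[C@]2(C)CC(=O)C(C)=CC[C@@H]12 | intermediate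
19 | (1S,3aR,5R,8aS)-3a,6-dimethyl-1-(prop-1-en-2-yl)-1,2,3,3a,4,5,8,8a-octahydroazulen-5-ol | C=C(C)[C@H]1CC[C@]2(C)C[C@@H](O)C(C)=CC[C@@H]12 | intermediate
20 | (1S,3aR,5R,6R,7S,8aS)-6,7-epoxy-3a,6-dimethyl-1-(prop-1-en-2-yl)decahydroazulen-5-ol | C=C(C)[C@H]1CC[C@]2(C)C[C@@H](O)[C@@]3(C)O[C@H]3C[C@@H]12 | intermediate
21 | secondary ozonide (3-methyl-1,2,4-trioxolan-3-yl at C1) of 20 | CC1(OCOO1)[C@H]2CC[C@]3(C)C[C@@H](O)[C@@]4(C)O[C@H]4C[C@@H]23 | intermediate
22 | 1-[(1S,3aR,5R,6R,7S,8aS)-6,7-epoxy-5-hydroxy-3a,6-dimethyldecahydroazulen-1-yl]ethan-1-one | CC(=O)[C@H]1CC[C@]2(C)C[C@@H](O)[C@@]3(C)O[C@H]3C[C@@H]12 | intermediate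
23 | (S)-2-hydroxy-1,2,2-triphenylethyl acetate [(S)-HYTRA] | CC(=O)O[C@@H](c1ccccc1)C(O)(c1ccccc1)c1ccccc1 | starting material
24 | methacrolein | C=C(C)C=O | starting material
25 | dilithio enolate of 23 | C=C([O-])O[C@@H](c1ccccc1)C([O-])(c1ccccc1)c1ccccc1.[Li+].[Li+] | intermediate
26 | (S)-2-hydroxy-1,2,2-triphenylethyl (3S)-3-hydroxy-4-methylpent-4-enoate | C=C(C)[C@H](CC(=O)O[C@@H](c1ccccc1)C(O)(c1ccccc1)c1ccccc1)O | intermediate
27 | (S)-2-hydroxy-1,2,2-triphenylethyl (3S)-3-[(tert-butyldimethylsilyl)oxy]-4-methylpent-4-enoate | C=C(C)[C@H](CC(=O)O[C@@H](c1ccccc1)C(O)(c1ccccc1)c1ccccc1)O[Si](C)(C)C(C)(C)C | intermediate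
28 | (3S)-3-[(tert-butyldimethylsilyl)oxy]-4-methylpent-4-en-1-ol | C=C(C)[C@H](CCO)O[Si](C)(C)C(C)(C)C | intermediate
29 | tert-butyl{[(3S)-5-iodo-2-methylpent-1-en-3-yl]oxy}dimethylsilane | C=C(C)[C@H](CCI)O[Si](C)(C)C(C)(C)C | intermediate
30 | (3S)-3-[(tert-butyldimethylsilyl)oxy]-4-methylpent-4-enyllithium | C=C(C)[C@H](CC[Li])O[Si](C)(C)C(C)(C)C | intermediate
31 | (3S)-3-[(tert-butyldimethylsilyl)oxy]-4-methylpent-4-enylcerium dichloride | C=C(C)[C@H](CC[Ce](Cl)Cl)O[Si](C)(C)C(C)(C)C | intermediate
32 | (2S,5S)-5-[(tert-butyldimethylsilyl)oxy]-2-[(1S,3aR,5R,6R,7S,8aS)-6,7-epoxy-5-hydroxy-3a,6-dimethyldecahydroazulen-1-yl]-6-methylhept-6-en-2-ol | C=C(C)[C@H](CC[C@](C)(O)[C@H]1CC[C@]2(C)C[C@@H](O)[C@@]3(C)O[C@H]3C[C@@H]12)O[Si](C)(C)C(C)(C)C | intermediate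
33 | (1S,3aR,6S,7S,8aS)-1-[(2S,5S)-5-[(tert-butyldimethylsilyl)oxy]-2-hydroxy-6-methylhept-6-en-2-yl]-6,7-epoxy-3a,6-dimethyloctahydroazulen-5(1H)-one | C=C(C)[C@H](CC[C@](C)(O)[C@H]1CC[C@]2(C)CC(=O)[C@@]3(C)O[C@H]3C[C@@H]12)O[Si](C)(C)C(C)(C)C | intermediate
34 | (1S,3aR,6S,7S,8aS)-1-[(2S,5S)-2,5-dihydroxy-6-methylhept-6-en-2-yl]-6,7-epoxy-3a,6-dimethyloctahydroazulen-5(1H)-one | C=C(C)[C@H](CC[C@](C)(O)[C@H]1CC[C@]2(C)CC(=O)[C@@]3(C)O[C@H]3C[C@@H]12)O | intermediate
35 | (3S,6S)-6-[(1S,3aR,6S,7S,8aS)-6,7-epoxy-3a,6-dimethyl-5-oxodecahydroazulen-1-yl]-6-hydroxy-2-methylhept-1-en-3-yl acetate | C=C(C)[C@H](CC[C@](C)(O)[C@H]1CC[C@]2(C)CC(=O)[C@@]3(C)O[C@H]3C[C@@H]12)OC(C)=O | target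

Total step count: 21.
Longest linear sequence: 16 steps (steps 1–7, 9–13 and 18–21). Step 8 and steps 14–17 are side branches.

**Steps most likely to fail**

Step 9. Both α-carbons are methylenes, so C4 may migrate in competition with C7. Repeated insertion or collapse of the betaine to a spiro-epoxide may also erode the yield. The fallback fixes the regiochemistry by enolate formation instead of migratory aptitude. It sets out from 13 and rejoins the route at 18, so step 10 is also bypassed.
- LDA/TMSCl would remove the more accessible C7 proton and give the trimethylsilyl enol ether F1.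
- Chloro(methyl)carbene (1,1-dichloroethane, n-BuLi, −35 °C) should add to this electron-rich alkene in preference to the isopropenyl group, giving the chloro(methyl)siloxycyclopropane F2.
- Heating F2 in toluene opens the cyclopropane electrocyclically across the former C5–C7 bond with loss of the silyl chloride and gives the 6-methyl enone 18. The same C5–C6 and C6–C7 bonds are formed.

Step 7. The α-keto radical may be reduced before it cyclises, or the C8a radical may take hydrogen on the methyl-bearing face and drift toward a cis fusion. The fallback replaces the radical closure by a concerted, directed hydrometalation and a polar ring closure. It sets out from 7 and rejoins at 13.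
- An Eschenmoser–Claisen rearrangement (N,N-dimethylacetamide dimethyl acetal, xylene, reflux) would give the dimethylamide F3.
- The amide carbonyl then directs a cationic rhodium- or iridium-catalysed hydroboration with pinacolborane to the neighbouring exocyclic methylene only, on the face that carries the amide arm. This gives the primary pinacol boronate F4.
- NaBO3 oxidation gives the hydroxy amide F5, with H8a already trans to the methyl group.
- MeLi converts this into the hydroxy ketone F6, and I2/PPh3/imidazole gives the iodo ketone F7.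
- Kinetic enolisation at the methyl group (LDA, −78 °C to rt) closes C7–C8 by 6-exo-tet alkylation to 13.

Step 18. The nucleophile may attack the face of the C9 carbonyl opposite to the Felkin–Anh forecast, or enolisation of the acetyl group may consume the reagent. The fallback brings in the two carbon ligands of C9 in the reverse order. It sets out from 22 and rejoins at 32.
- A haloform cleavage (NaOBr, aqueous dioxane, 0 °C) would give the C1 carboxylic acid F8.
- Coupling with N,O-dimethylhydroxylamine (EDCI) gives the Weinreb amide F9.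
- Organolithium 30 (2.2 equiv) gives the chain ketone F10.
- Methylcerium dichloride or MeMgBr then adds to this ketone, so methyl and chain exchange roles and the same intrinsic facial bias now leads to 32.

**Further compounds**

F1 | step 9 | {[(1S,3aR,7aS)-3a-methyl-1-(prop-1-en-2-yl)-2,3,3a,4,7,7a-hexahydro-1H-inden-5-yl]oxy}trimethylsilane | C=C(C)[C@H]1CC[C@]2(C)CC(O[Si](C)(C)C)=CC[C@@H]12
F2 | step 9 | chloro(methyl)carbene adduct of F1 (1-chloro-1-methyl-2-siloxycyclopropane fused at C5–C7) | C=C(C)[C@H]1CC[C@]2(C)CC3(O[Si](C)(C)C)C(C)(Cl)C3C[C@@H]12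
F3 | step 7 | 2-[(1R,3R)-1-methyl-2-methylidene-3-(prop-1-en-2-yl)cyclopentyl]-N,N-dimethylacetamide | C=C(C)[C@H]1CC[C@](C)(CC(=O)N(C)C)C1=C
F4 | step 7 | pinacol boronate from directed hydroboration of F3 | C=C(C)[C@H]1CC[C@](C)(CC(=O)N(C)C)[C@H]1CB2OC(C)(C)C(C)(C)O2
F5 | step 7 | 2-[2-(hydroxymethyl)-1-methyl-3-(prop-1-en-2-yl)cyclopentyl]-N,N-dimethylacetamide (CH2OH, methyl and isopropenyl all cis) | C=C(C)[C@H]1CC[C@](C)(CC(=O)N(C)C)[C@H]1CO
F6 | step 7 | 1-[2-(hydroxymethyl)-1-methyl-3-(prop-1-en-2-yl)cyclopentyl]propan-2-one (same relative configuration) | C=C(C)[C@H]1CC[C@](C)(CC(C)=O)[C@H]1CO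
F7 | step 7 | 1-[2-(iodomethyl)-1-methyl-3-(prop-1-en-2-yl)cyclopentyl]propan-2-one (same relative configuration) | C=C(C)[C@H]1CC[C@](C)(CC(C)=O)[C@H]1CI
F8 | step 18 | (1S,3aR,5R,6R,7S,8aS)-6,7-epoxy-5-hydroxy-3a,6-dimethyldecahydroazulene-1-carboxylic acid | O=C(O)[C@H]1CC[C@]2(C)C[C@@H](O)[C@@]3(C)O[C@H]3C[C@@H]12
F9 | step 18 | N-methoxy-N-methylamide of F8 | CON(C)C(=O)[C@H]1CC[C@]2(C)C[C@@H](O)[C@@]3(C)O[C@H]3C[C@@H]12
F10 | step 18 | (4S)-4-[(tert-butyldimethylsilyl)oxy]-1-[(1S,3aR,5R,6R,7S,8aS)-6,7-epoxy-5-hydroxy-3a,6-dimethyldecahydroazulen-1-yl]-5-methylhex-5-en-1-one | C=C(C)[C@H](CCC(=O)[C@H]1CC[C@]2(C)C[C@@H](O)[C@@]3(C)O[C@H]3C[C@@H]12)O[Si](C)(C)C(C)(C)C
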